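**Retrosynthetic overview**

- The strategy rests on ring B: the tertiary carbinol C4 (4β-OH) and the acrylate-bearing C7 lie 1,4-cis across the C5=C6 alkene (eudesmane numbering), the signature of a net-retention palladium 1,4-opening of a 4β,5β-epoxy-6-ene by a carbon nucleophile.
- Disconnections, last to first: C3–O angelate ester; C11=C13 methylene (HWE with formaldehyde); C7–C11 bond (Tsuji–Trost alkylation of the vinyl epoxide with trimethyl phosphonoacetate); epoxide from the 4,6-dien-3β-ol; dienol from the 4-en-3-one.
- Ring order: ring B is bought as 2-methylcyclohexanone; ring A is annulated onto it by an auxiliary-controlled Michael addition (C10–C1) and an aldol condensation (C4–C5); no further ring is formed.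
- Stereochemistry: C10 from the (R)-1-phenylethylamine imine; C3 by α-face hydride; C4 and C5 by hydroxyl-directed epoxidation; C7 by double inversion at palladium; the Z-enoate is bought with angelic acid.

Key step: step 7

Remark: eudesmane numbering is used for all bicyclic compounds (ring A = C1–C5 and C10, ring B = C5–C10), and β is the face of the C10 methyl group.
Remark: catalyst-bound species and fleeting adducts (π-allylpalladium complexes, HWE betaines) are discussed in the Why lines and carry no numbers; only intermediates that accumulate in the flask are numbered.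
Remark: the Michael step is expected to give high but not complete enantiomeric purity; if needed it would be raised by recrystallising a crystalline intermediate such as diol 14.

Step 1
Reactants: 1 2-methylcyclohexanone (racemic); 2 (R)-1-phenylethylamine
Product: 3 N-[(R)-1-phenylethyl]-2-methylcyclohexan-1-imine
Conditions: TsOH·H2O (cat.), toluene, reflux, Dean–Stark
Reagents that add atoms: none
Why: Acid-catalysed ketone–primary amine condensation driven by azeotropic removal of water; the stereocentre of 1 is irrelevant because the imine equilibrates through its enamine tautomers.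

Step 2
Reactants: 3 N-[(R)-1-phenylethyl]-2-methylcyclohexan-1-imine; 4 ethyl vinyl ketone
Product: 6 (S)-2-methyl-2-(3-oxopentyl)cyclohexanone, via Michael adduct imine 5 (not isolated)
Conditions: 4 (1.2 equiv), THF, 40 °C, dark; then 20% aq. AcOH, rt
Reagents that add atoms: water (O)
Why: Deracemising chiral-imine Michael addition: 3 reacts through its more substituted secondary enamine tautomer in a compact aza-ene-like transition state with internal N–H to carbon proton transfer, the enone approaching the enamine face away from the phenyl group of the (R)-auxiliary, which sets the quaternary C10 as S; mild aqueous acid then hydrolyses the adduct imine and returns the amine.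

Step 3
Reactants: 6 (S)-2-methyl-2-(3-oxopentyl)cyclohexanone
Product: 8 (4aS)-1,4a-dimethyl-4,4a,5,6,7,8-hexahydronaphthalen-2(3H)-one, via aldol ketol 7 (not isolated)
Conditions: NaOMe (0.3 equiv), MeOH, 60 °C
Reagents that add atoms: none
Why: Intramolecular aldol condensation (the ring-closing half of a Robinson annulation): the enolate at the ethyl-ketone methylene adds to the ring carbonyl to form C4–C5 and ring A, and E1cB dehydration of ketol 7 gives the conjugated enone; C10 has no α-hydrogen and cannot epimerise.

Step 4
Reactants: 8 (4aS)-1,4a-dimethyl-4,4a,5,6,7,8-hexahydronaphthalen-2(3H)-one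
Product: 9 (4aS)-1,4a-dimethyl-4,4a,5,6-tetrahydronaphthalen-2(3H)-one
Conditions: chloranil (1.3 equiv), t-BuOH, reflux
Reagents that add atoms: none
Why: Quinone dehydrogenation: chloranil abstracts hydride from C7 of the 3,5-dienol tautomer of the enone and proton loss gives the linear 4,6-dien-3-one, the milder quinone favouring this path over dehydrogenation at C1–C2; C10 is not involved.

Step 5
Reactants: 9 (4aS)-1,4a-dimethyl-4,4a,5,6-tetrahydronaphthalen-2(3H)-one
Product: 10 (2S,4aS)-1,4a-dimethyl-2,3,4,4a,5,6-hexahydronaphthalen-2-ol
Conditions: NaBH4, CeCl3·7H2O, MeOH, −20 → 0 °C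
Reagents that add atoms: none
Why: Luche reduction: the cerium-activated carbonyl takes hydride 1,2 with no conjugate reduction of the dienone, delivered axially from the α face, so the new C3 hydroxyl should emerge pseudo-equatorial and β (3S).

Step 6
Reactants: 10 (2S,4aS)-1,4a-dimethyl-2,3,4,4a,5,6-hexahydronaphthalen-2-ol
Product: 11 (3S,4S,5R,10S)-4β,5β-epoxy-4α,10β-dimethyl-octal-6-en-3β-ol
Conditions: VO(acac)2 (3 mol %), t-BuOOH (1.2 equiv, in decane), CH2Cl2, 0 °C → rt; Et3N-deactivated silica
Reagents that add atoms: tert-butyl hydroperoxide (CC(C)(C)OO)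
Why: Vanadium-catalysed hydroxyl-directed epoxidation: the alkoxyvanadium peroxide formed at the 3β-oxygen transfers oxygen intramolecularly to the adjacent electron-rich tetrasubstituted C4=C5 bond on the hydroxyl-bearing β face, fixing C4 and C5 and leaving the remote C6=C7 alkene untouched.

Step 7
Reactants: 11 (3S,4S,5R,10S)-4β,5β-epoxy-4α,10β-dimethyl-octal-6-en-3β-ol; 12 trimethyl phosphonoacetate
Product: 13 methyl 2-(dimethoxyphosphoryl)-2-[(3S,4R,7R,10S)-3β,4β-dihydroxy-eudesm-5-en-7β-yl]acetate (C7 chain is C11/C12 only; mixture at the phosphonate carbon)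
Conditions: Pd(PPh3)4 (5 mol %), 12 (1.5 equiv), degassed THF, rt → 45 °C
Reagents that add atoms: none
Why: Zerovalent palladium coordinates the C6=C7 alkene of 11 on the open α face, anti to the allylic C5–O bond, and ionises the strained epoxide with inversion to a C5–C6–C7 π-allyl complex of divalent palladium carrying the 4β-alkoxide; this alkoxide deprotonates 12, and the phosphonoacetate anion attacks C7 on the face opposite the metal (second inversion), releasing the catalyst. The closest known reaction type is the Tsuji–Trost 1,4-alkylation of cyclic 1,3-diene monoepoxides by stabilised carbon pronucleophiles under neutral conditions, which runs with net retention. No ring closes: the C7–C11 bond is joined intermolecularly on the preformed decalin while the C5–O bond breaks and the alkene moves from C6=C7 to C5=C6. The new stereocentre C7 is controlled by the double inversion, which puts the carbon nucleophile on the β face formerly held by the epoxide oxygen, cis to the liberated 4β-OH; the phosphonate-bearing carbon forms as a mixture that the next step erases. The step needs distal (C7) rather than proximal (C5) attack, secured because C5 is fully substituted and flanked by the quaternary C10 and C4 whereas C7 is a secondary terminus; β-hydride loss to a 5,7-dienol is the competing path and is held back by the excess of soft nucleophile.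

Step 8
Reactants: 13 methyl 2-(dimethoxyphosphoryl)-2-[(3S,4R,7R,10S)-3β,4β-dihydroxy-eudesm-5-en-7β-yl]acetate
Product: 14 methyl (3S,4R,7R,10S)-3β,4β-dihydroxyeudesma-5,11(13)-dien-12-oate
Conditions: 37% aq. HCHO (5 equiv), K2CO3 (2 equiv), THF–H2O, rt → 40 °C
Reagents that add atoms: formaldehyde (C=O)
Why: Horner–Wadsworth–Emmons methylenation: carbonate deprotonates the doubly activated phosphonate carbon, the carbanion adds to formaldehyde and elimination of dimethyl phosphate gives the 1,1-disubstituted C11=C13 alkene, erasing the mixed phosphonate centre without touching C7, whose hydrogen is not acidic towards carbonate.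

Step 9
Reactants: 15 angelic acid ((Z)-2-methylbut-2-enoic acid)
Product: 16 angelic 2,4,6-trichlorobenzoic anhydride
Conditions: 2,4,6-trichlorobenzoyl chloride (1.0 equiv), Et3N (1.05 equiv), toluene, 0 °C → rt; filter, use the filtrate
Reagents that add atoms: 2,4,6-trichlorobenzoyl chloride (O=C(Cl)c1c(Cl)cc(Cl)cc1Cl)
Why: Mixed-anhydride formation of the Yamaguchi type: the triethylammonium angelate is acylated at oxygen by the hindered aroyl chloride at low temperature with no nucleophilic catalyst present, so the Z alkene has no pathway to isomerise.

Step 10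
Reactants: 14 methyl (3S,4R,7R,10S)-3β,4β-dihydroxyeudesma-5,11(13)-dien-12-oate; 16 angelic 2,4,6-trichlorobenzoic anhydride
Product: 17 methyl (3S,4R,7R,10S)-3β-angeloyloxy-4β-hydroxyeudesma-5,11(13)-dien-12-oate (CNP0283268.1)
Conditions: 16 (2 equiv), i-Pr2NEt (2.5 equiv), toluene, 80 °C; no DMAP
Reagents that add atoms: none
Why: Acyl transfer from the mixed anhydride: the alcohol attacks the angeloyl carbonyl because the aroyl carbonyl is shielded by its two ortho chlorines, only the secondary equatorial 3β-OH reacts while the tertiary 4β-OH is too hindered, and leaving out DMAP or other conjugate-adding nucleophiles should keep the Z geometry; acylation at oxygen leaves C3 unchanged.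

**Compound list**

1 | 2-methylcyclohexanone (racemic) | CC1CCCCC1=O | starting material
2 | (R)-1-phenylethylamine | C[C@@H](N)c1ccccc1 | starting material
3 | N-[(R)-1-phenylethyl]-2-methylcyclohexan-1-imine (ring centre equilibrating) | C[C@@H](N=C1CCCCC1C)c1ccccc1 | intermediate
4 | ethyl vinyl ketone (pent-1-en-3-one) | C=CC(=O)CC | starting material
5 | Michael adduct imine, (S)-2-methyl-2-(3-oxopentyl)-N-[(R)-1-phenylethyl]cyclohexan-1-imine (not isolated) | CCC(=O)CC[C@]1(C)CCCCC1=N[C@H](C)c1ccccc1 | intermediate
6 | (S)-2-methyl-2-(3-oxopentyl)cyclohexanone | CCC(=O)CC[C@]1(C)CCCCC1=O | intermediate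
7 | aldol ketol, (4aS)-8a-hydroxy-1,4a-dimethyloctahydronaphthalen-2(1H)-one, mixture at C1 and C8a (not isolated) | C1CC2(O)C(C)C(=O)CC[C@]2(C)CC1 | intermediate
8 | (4aS)-1,4a-dimethyl-4,4a,5,6,7,8-hexahydronaphthalen-2(3H)-one (4-en-3-one) | C1CC2=C(C)C(=O)CC[C@]2(C)CC1 | intermediate
9 | (4aS)-1,4a-dimethyl-4,4a,5,6-tetrahydronaphthalen-2(3H)-one (4,6-dien-3-one) | C1=CC2=C(C)C(=O)CC[C@]2(C)CC1 | intermediate
10 | (2S,4aS)-1,4a-dimethyl-2,3,4,4a,5,6-hexahydronaphthalen-2-ol (4,6-dien-3β-ol) | C1=CC2=C(C)[C@@H](O)CC[C@]2(C)CC1 | intermediate
11 | (3S,4S,5R,10S)-4β,5β-epoxy-4α,10β-dimethyl-octal-6-en-3β-ol (vinyl epoxide) | C1=C[C@]23O[C@@]2(C)[C@@H](O)CC[C@]3(C)CC1 | intermediate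
12 | trimethyl phosphonoacetate | COC(=O)CP(=O)(OC)OC | starting material
13 | methyl 2-(dimethoxyphosphoryl)-2-[(3S,4R,7R,10S)-3β,4β-dihydroxy-eudesm-5-en-7β-yl]acetate (7α-H; mixture at the phosphonate carbon) | COC(=O)C(P(=O)(OC)OC)[C@H]1C=C2[C@](C)(CC[C@H](O)[C@]2(C)O)CC1 | intermediate
14 | methyl (3S,4R,7R,10S)-3β,4β-dihydroxyeudesma-5,11(13)-dien-12-oate (diol acrylate, 7α-H) | C=C(C(=O)OC)[C@H]1C=C2[C@](C)(CC[C@H](O)[C@]2(C)O)CC1 | intermediate
15 | angelic acid, (Z)-2-methylbut-2-enoic acid | C/C=C(/C)C(=O)O | starting material
16 | angelic 2,4,6-trichlorobenzoic anhydride | C/C=C(/C)C(=O)OC(=O)c1c(Cl)cc(Cl)cc1Cl | intermediate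
17 | methyl (3S,4R,7R,10S)-3β-angeloyloxy-4β-hydroxyeudesma-5,11(13)-dien-12-oate (CNP0283268.1) | C=C(C(=O)OC)[C@H]1C=C2[C@](C)(CC[C@H](OC(=O)/C(C)=C\C)[C@]2(C)O)CC1 | target

**Step count**

Total steps: 10. Longest linear sequence: 9 (steps 1–8 and step 10, from 2-methylcyclohexanone); step 9 is a one-step side branch from angelic acid.

**Steps most likely to fail**

1. Step 7. The weakly acidic, bulky phosphonoacetate may be transferred too slowly to the π-allyl intermediate, so that β-hydride elimination to a dienol or catalyst decay outruns C–C bond formation; slow capture could also erode the C7 face fidelity through palladium-for-palladium exchange on the allyl complex. Fallback: setting out from vinyl epoxide 11, dimethyl malonate, the archetypal pronucleophile for neutral vinyl-epoxide alkylation, would be used under the same Pd(PPh3)4/THF conditions to give the 7β-malonate diol F1 by the same double-inversion pathway. Half-saponification (KOH, 1 equiv, MeOH–H2O, 0 °C → rt) would give the malonic half-ester F2. Decarboxylative Mannich methylenation (paraformaldehyde, Et2NH, EtOAc, reflux) would then install the C11=C13 methylene with loss of carbon dioxide, coming back to the route at diol acrylate 14 and bypassing 13.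

2. Step 6. Oxidation may stray to the C6=C7 alkene or take the allylic alcohol back to the dienone, and the tertiary allylic epoxide may open under the Lewis-acidic conditions or on silica.

3. Step 10. The angelate may isomerise from Z to E during acyl transfer, or acylation of the hindered secondary hydroxyl next to the quaternary carbinol may stall. Fallback: setting out from diol acrylate 14, Steglich esterification of the 3β-OH with 2-[bis(2,2,2-trifluoroethoxy)phosphoryl]propanoic acid (DCC, DMAP cat., CH2Cl2, 0 °C → rt) would give the phosphonopropionate ester F3. Still–Gennari olefination with acetaldehyde (KN(SiMe3)2, 1.0 equiv, 18-crown-6, THF, −78 °C) would then build the Z-trisubstituted enoate in place and arrive at target 17; one equivalent of base is used so that only the far more acidic phosphonate C–H is deprotonated and not the tertiary OH. Angelic acid and step 9 are then not needed.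

**Further compounds**

F1 | step 7 | dimethyl 2-[(3S,4R,7R,10S)-3β,4β-dihydroxy-eudesm-5-en-7β-yl]malonate (C7 chain is the malonate only) | COC(=O)C(C(=O)OC)[C@H]1C=C2[C@](C)(CC[C@H](O)[C@]2(C)O)CC1
F2 | step 7 | malonic half-ester of F1, 2-[(3S,4R,7R,10S)-3β,4β-dihydroxy-eudesm-5-en-7β-yl]-3-methoxy-3-oxopropanoic acid (mixture at the malonate carbon) | COC(=O)C(C(=O)O)[C@H]1C=C2[C@](C)(CC[C@H](O)[C@]2(C)O)CC1
F3 | step 10 | methyl (3S,4R,7R,10S)-3β-{2-[bis(2,2,2-trifluoroethoxy)phosphoryl]propanoyloxy}-4β-hydroxyeudesma-5,11(13)-dien-12-oate (mixture at the phosphonate carbon) | C=C(C(=O)OC)[C@H]1C=C2[C@](C)(CC[C@H](OC(=O)C(C)P(=O)(OCC(F)(F)F)OCC(F)(F)F)[C@]2(C)O)CC1
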